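**Retrosynthetic overview**

1. Isomuronic acid 15 ⇐ methyl ester 14 by hydrolysis of the ester on C4 (ring numbering as furan-2(5H)-one: O1–C2(=O)–C3(CH3)=C4(CO2H)–C5H(chain)).
2. 14 ⇐ aldehyde 4 + acyl bromide 12 in one pot: addition of the acyl bromide across the aldehyde C=O makes O1–C2 and C5–Br (racemic 1-bromoalkyl ester 13); a nickel-catalysed enantioconvergent reductive coupling of C5–Br with the alkenyl triflate on C4 then forms the C4–C5 bond, which closes the only ring (the butenolide) and sets C5.
3. Enabling feature: C5 carries the ring oxygen O1 that is acylated by C2, so it is an aldehyde carbon in disguise, and it stands 1,5 to the sp2 carbon C4 of the C3=C4 bond of the furanone. A 1-bromoalkyl ester (acyloxy-stabilised, nickel-activatable C–Br on C5) and a Z-enol triflate on C4 (cis to C2) can therefore be bridged by nickel.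
4. 4 ⇐ ω-pentadecalactone 1 (Weinreb amide, MeMgBr, oxidation); 12 ⇐ tert-butyl propanoate 5 + dimethyl oxalate 6 (Claisen, Z-enol triflate, tert-butyl cleavage, acyl bromide).

Key step: step 8

Remarks on the chemistry:
- The target SMILES corresponds to the (R) configuration at C5.
- Assumption: the sense of induction of the chiral nickel catalyst in step 8 cannot be predicted with certainty. L* denotes whichever enantiomer of 2,2'-(cyclopropane-1,1-diyl)bis(3a,8a-dihydro-8H-indeno[1,2-d]oxazole) delivers (R) at C5, to be fixed in the first run; both enantiomers are commercial.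

**Route**

Step 1
Reactants: 1 ω-pentadecalactone (oxacyclohexadecan-2-one)
Product: 2 15-hydroxy-N-methoxy-N-methylpentadecanamide
Conditions: MeNH(OMe)·HCl, iPrMgCl, THF, −20 to 0 °C; aq. NH4Cl
Reagents that add atoms: N,O-dimethylhydroxylamine hydrochloride, CNOC.Cl
Why: Aminolysis of the lactone by the chloromagnesium amide (Weinreb amide formation from an ester) should open the 16-membered ring cleanly, the product being protected from further attack as its magnesium alkoxide.

Step 2
Reactants: 2 15-hydroxy-N-methoxy-N-methylpentadecanamide
Product: 3 16-hydroxyhexadecan-2-one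
Conditions: MeMgBr (3 equiv), THF, 0 °C; aq. NH4Cl
Reagents that add atoms: methylmagnesium bromide, C[Mg]Br
Why: Weinreb ketone synthesis: after deprotonation of the alcohol, addition to the amide gives a stable five-membered magnesium chelate that collapses to the methyl ketone only on work-up, so no tertiary alcohol should form.

Step 3
Reactants: 3 16-hydroxyhexadecan-2-one
Product: 4 15-oxohexadecanal
Conditions: Dess–Martin periodinane, CH2Cl2, rt
Reagents that add atoms: none
Why: Dess–Martin oxidation should take the primary alcohol to the aldehyde under neutral conditions without over-oxidation and without touching the methyl ketone.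

Step 4
Reactants: 5 tert-butyl propanoate; 6 dimethyl oxalate
Product: 8 1-tert-butyl 4-methyl 2-methyl-3-oxobutanedioate, via lithium enolate 7 (not isolated)
Conditions: LiN(iPr)2, THF, −78 °C; then add to 6 (1.5 equiv), −78 °C to rt; aq. HCl
Reagents that add atoms: none
Why: Crossed Claisen condensation: the ester enolate acylates the non-enolisable, highly electrophilic oxalate, and the acidic product is deprotonated by the methoxide released, which shields it from a second addition.

Step 5
Reactants: 8 1-tert-butyl 4-methyl 2-methyl-3-oxobutanedioate
Product: 10 4-tert-butyl 1-methyl (2Z)-3-methyl-2-(trifluoromethanesulfonyloxy)but-2-enedioate, via sodium enolate 9 (not isolated)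
Conditions: NaH, Et2O, 0 °C; then Tf2O, −78 to 0 °C
Reagents that add atoms: trifluoromethanesulfonic anhydride, O=S(=O)(OS(=O)(=O)C(F)(F)F)C(F)(F)F
Why: O-sulfonylation of the enolate (enol triflate formation); the six-membered sodium chelate between the enolate oxygen and the tert-butyl ester carbonyl should fix the Z geometry (OTf cis to CO2tBu), as is usual for β-keto esters.

Step 6
Reactants: 10 4-tert-butyl 1-methyl (2Z)-3-methyl-2-(trifluoromethanesulfonyloxy)but-2-enedioate
Product: 11 (2Z)-4-methoxy-2-methyl-4-oxo-3-(trifluoromethanesulfonyloxy)but-2-enoic acid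
Conditions: TFA, CH2Cl2, rt
Reagents that add atoms: none
Why: Acidolysis of the tert-butyl ester (E1 loss of isobutene) should free the C2 carboxylic acid while the methyl ester, the alkenyl triflate and the geometry of the tetrasubstituted alkene are stable to TFA.

Step 7
Reactants: 11 (2Z)-4-methoxy-2-methyl-4-oxo-3-(trifluoromethanesulfonyloxy)but-2-enoic acid
Product: 12 methyl (2Z)-4-bromo-3-methyl-4-oxo-2-(trifluoromethanesulfonyloxy)but-2-enoate
Conditions: (COBr)2, DMF (cat.), CH2Cl2, 0 °C to rt; evaporate, use crude
Reagents that add atoms: oxalyl bromide, BrC(=O)C(=O)Br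
Why: Acyl bromide formation under Vilsmeier-type catalysis by DMF should proceed at or below room temperature and gives only volatile by-products, so 12 can be used without purification.

Step 8
Reactants: 4 15-oxohexadecanal; 12 methyl (2Z)-4-bromo-3-methyl-4-oxo-2-(trifluoromethanesulfonyloxy)but-2-enoate
Product: 14 methyl (2R)-4-methyl-5-oxo-2-(14-oxopentadecyl)-2,5-dihydrofuran-3-carboxylate, via racemic 1-bromoalkyl ester 13 (not isolated)
Conditions: ZnBr2 (2 mol%), CH2Cl2, −10 °C to rt; solvent switch to THF; then slow addition to NiBr2(dme) (10 mol%), L* (12 mol%), Mn powder (3 equiv), NaI (0.5 equiv), THF/DMA, 0 °C, 0.02 M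
Reagents that add atoms: none
Why: Proposed new method: the ZnBr2-catalysed addition of the acyl bromide across the aldehyde C=O (known 1-haloalkyl ester formation) makes the O1–C2 and C5–Br bonds and gives racemic 13; zerovalent nickel then inserts into the C4–OTf bond, the monovalent alkenylnickel formed on reduction by Mn abstracts the bromine atom from C5, and the planar α-acyloxyalkyl radical recombines with the chiral nickel centre to a six-membered oxa-nickelacycle whose C(sp2)–C(sp3) reductive elimination forms the C4–C5 bond. The closest known reaction types are the nickel/bis(oxazoline)-catalysed enantioconvergent couplings of racemic 1-bromoalkyl esters (made in the flask from aldehydes and acyl bromides) with alkylzinc reagents and the nickel-catalysed enantioselective reductive couplings of alkenyl bromides with racemic benzylic chlorides; the proposal joins the two electrophile classes in one molecule. The single ring, the furan-2(5H)-one, is closed in a five-membered mode that is not a Baldwin-type attack but a ring contraction of the nickelacycle by reductive elimination, so the 5-endo problem of a direct radical addition to C3=C4 does not arise. The new stereocentre C5 is set under catalyst control: both enantiomers of 13 give the same radical, and L* on nickel decides the face on which the C5–Ni bond and then the C4–C5 bond form (enantioconvergence). The step needs cyclisation to win over intermolecular coupling, β-hydride loss and plain reduction of C5–Br, which should be secured by the Z geometry of the alkene (C2 and OTf cis, holding C4 and C5 in a 1,5 relation), by high dilution with slow addition and by fast capture of the radical at the nickel centre of the same molecule; the remote methyl ketone and the methyl ester should be inert both to ZnBr2/acyl bromide at low temperature and to Ni/Mn.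

Step 9
Reactants: 14 methyl (2R)-4-methyl-5-oxo-2-(14-oxopentadecyl)-2,5-dihydrofuran-3-carboxylate
Product: 15 isomuronic acid [(2R)-4-methyl-5-oxo-2-(14-oxopentadecyl)-2,5-dihydrofuran-3-carboxylic acid]
Conditions: 6 M aq. HCl, 1,4-dioxane, 90 °C
Reagents that add atoms: water, O
Why: Acid-catalysed ester hydrolysis (AAC2) should free the C4 acid; the lactone can open and re-close reversibly under these conditions, but C5 is never deprotonated, so the stereocentre should be retained, which is why base is avoided.

**Compound list**

1 | ω-pentadecalactone (oxacyclohexadecan-2-one) | O=C1CCCCCCCCCCCCCCO1 | starting material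
2 | 15-hydroxy-N-methoxy-N-methylpentadecanamide | CON(C)C(=O)CCCCCCCCCCCCCCO | intermediate
3 | 16-hydroxyhexadecan-2-one | CC(=O)CCCCCCCCCCCCCCO | intermediate
4 | 15-oxohexadecanal | CC(=O)CCCCCCCCCCCCCC=O | intermediate
5 | tert-butyl propanoate | CCC(=O)OC(C)(C)C | starting material
6 | dimethyl oxalate | COC(=O)C(=O)OC | starting material
7 | lithium enolate of tert-butyl propanoate (not isolated) | CC=C([O-])OC(C)(C)C.[Li+] | intermediate
8 | 1-tert-butyl 4-methyl 2-methyl-3-oxobutanedioate | COC(=O)C(=O)C(C)C(=O)OC(C)(C)C | intermediate
9 | sodium (Z)-enolate of 8 (not isolated) | COC(=O)/C([O-])=C(\C)C(=O)OC(C)(C)C.[Na+] | intermediate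
10 | 4-tert-butyl 1-methyl (2Z)-3-methyl-2-(trifluoromethanesulfonyloxy)but-2-enedioate | COC(=O)/C(OS(=O)(=O)C(F)(F)F)=C(\C)C(=O)OC(C)(C)C | intermediate
11 | (2Z)-4-methoxy-2-methyl-4-oxo-3-(trifluoromethanesulfonyloxy)but-2-enoic acid | COC(=O)/C(OS(=O)(=O)C(F)(F)F)=C(\C)C(=O)O | intermediate
12 | methyl (2Z)-4-bromo-3-methyl-4-oxo-2-(trifluoromethanesulfonyloxy)but-2-enoate | COC(=O)/C(OS(=O)(=O)C(F)(F)F)=C(\C)C(=O)Br | intermediate
13 | 4-(1-bromo-15-oxohexadecyl) 1-methyl (2Z)-3-methyl-2-(trifluoromethanesulfonyloxy)but-2-enedioate, racemic at the CHBr carbon (not isolated) | CC(=O)CCCCCCCCCCCCCC(Br)OC(=O)/C(C)=C(\OS(=O)(=O)C(F)(F)F)C(=O)OC | intermediate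
14 | methyl (2R)-4-methyl-5-oxo-2-(14-oxopentadecyl)-2,5-dihydrofuran-3-carboxylate | CC(=O)CCCCCCCCCCCCC[C@H]1OC(=O)C(C)=C1C(=O)OC | intermediate
15 | isomuronic acid, (2R)-4-methyl-5-oxo-2-(14-oxopentadecyl)-2,5-dihydrofuran-3-carboxylic acid | CC(=O)CCCCCCCCCCCCC[C@H]1OC(=O)C(C)=C1C(=O)O | target

**Step count and risks**

Total step count: 9. Longest linear sequence: 6 steps (steps 4, 5, 6, 7, 8, 9).

Steps most likely to fail:

1. Step 8 (proposed new method). The ring closure may be outrun by intermolecular coupling, by reduction of the C5–Br bond or by β-hydride loss from the α-acyloxyalkyl nickel species, or the facial discrimination at nickel may be poor. The fallback uses known chemistry, sets out from 10 and 4 and comes back at 14. The C4–C5 bond would be made intermolecularly by a catalytic asymmetric Nozaki–Hiyama–Kishi reaction of enol triflate 10 with aldehyde 4 (CrCl2 (cat.) with a chiral sulfonamide ligand, NiCl2(2,9-dimethyl-1,10-phenanthroline) (cat.), Mn, Cp2ZrCl2, LiCl, MeCN), which is selective for the aldehyde over the ketone. It should give 4-tert-butyl 1-methyl (2E)-2-[(1R)-1-hydroxy-15-oxohexadecyl]-3-methylbut-2-enedioate F1. TFA in CH2Cl2 then cleaves the tert-butyl ester and the cis-disposed hydroxy acid lactonises to 14.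

2. Step 7. Reversible addition–elimination of bromide or HBr at the triflate-bearing carbon may scramble the alkene geometry or displace the triflate, and the acyl bromide may hydrolyse on handling. The fallback sets out from 10 and comes back at 14 without the free acid and without oxalyl bromide. SOCl2 (neat, rt) should convert the tert-butyl ester of 10 directly into methyl (2Z)-4-chloro-3-methyl-4-oxo-2-(trifluoromethanesulfonyloxy)but-2-enoate F2, the methyl ester being inert. ZnCl2-catalysed addition of F2 across the aldehyde C=O of 4 gives 4-(1-chloro-15-oxohexadecyl) 1-methyl (2Z)-3-methyl-2-(trifluoromethanesulfonyloxy)but-2-enedioate F3. F3 enters the nickel stage of step 8 (NaI for halide exchange in the flask) and should lead to 14.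

3. Step 9. Hydrolysis of the hindered, conjugated ester may be slow, with acid-induced aldol condensation at the methyl ketone competing. The fallback sets out from 14 and comes back at 15 through the ring-opened form. LiOH (excess) in THF/H2O at 0 °C to rt should first open the lactone, after which C5 is a non-acidic allylic carbinol, and then saponify the methyl ester. This gives (2E)-2-[(1R)-1-hydroxy-15-oxohexadecyl]-3-methylbut-2-enedioic acid F4 as its dilithium salt. Acidification with 1 M HCl re-closes the butenolide through the cis-disposed C2 carboxyl group to 15.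

Further compounds
F1 | step 8 | 4-tert-butyl 1-methyl (2E)-2-[(1R)-1-hydroxy-15-oxohexadecyl]-3-methylbut-2-enedioate | CC(=O)CCCCCCCCCCCCC[C@@H](O)/C(C(=O)OC)=C(\C(=O)OC(C)(C)C)C
F2 | step 7 | methyl (2Z)-4-chloro-3-methyl-4-oxo-2-(trifluoromethanesulfonyloxy)but-2-enoate | COC(=O)/C(OS(=O)(=O)C(F)(F)F)=C(\C)C(=O)Cl
F3 | step 7 | 4-(1-chloro-15-oxohexadecyl) 1-methyl (2Z)-3-methyl-2-(trifluoromethanesulfonyloxy)but-2-enedioate | CC(=O)CCCCCCCCCCCCCC(Cl)OC(=O)/C(C)=C(\OS(=O)(=O)C(F)(F)F)C(=O)OC
F4 | step 9 | (2E)-2-[(1R)-1-hydroxy-15-oxohexadecyl]-3-methylbut-2-enedioic acid | CC(=O)CCCCCCCCCCCCC[C@@H](O)/C(C(=O)O)=C(\C(=O)O)C
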